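Atom labels follow the target **14**: ring A is C1–C6 (C1 spiro, C2 and C6 carbonyls, C3 acylated, C4 enol carbon, C5 bearing methyl and prenyl); the hydrindane is C1'–C7a' (C5' = C1). Names of compounds without ring A use the same hydrindane numbers without primes.

## The problem

Target **14** joins an acylated, enolised cyclohexane-1,3,5-trione (ring A) through a spiro carbon to ring B of a cis-fused hydrindane. Ring C carries a tertiary carbinol at C3' and ring B a second one at C7'. There are seven stereocentres: C3', C3a', C7a' and C7' on the hydrindane, the spiro carbon C1 (stereogenic only because C2 and C6 differ), the quaternary C5, and the side-chain centre of the (R)-2-methylbutanoyl group. Ring C, the C7' hydroxyl and the C6 carbonyl all lie on one face of ring B, and the C3' hydroxyl points over that same face. C3' can therefore control C3a' and C7a' directly and, through a tether, C1 and C7'. C5 is four bonds from the nearest stereocentre and needs external control, and the acyl centre must come from the chiral pool and escape enolisation. The sensitive groups are two tertiary alcohols (ionisation in acid), a C6 ketone between two quaternary carbons (retro-Claisen cleavage by nucleophilic base), an ambident triketone (O versus C alkylation) and a prenyl alkene that tolerates neither ozone nor oxidising radicals. The enabling feature is that C1 bears two carbonyl carbons and two methylene groups (C4', C6'), so it is the carbon of dimethyl malonate (**1**) alkylated twice. The other ten carbons of rings B and C are the skeleton of (S)-linalool (**2**) with its carbinol centre intact: C4' is the vinyl CH2, C6' a terminal methyl, and the C3a'–C7a' bond joins linalool C2 to C6.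

## Retrosynthesis

**14 ⇒ 13.** The C5–CH2 bond of the prenyl group is cut last. C5 has no neighbour that could direct it, so it is best set in a separate, catalyst-controlled alkylation of the planar trione enolate. Installing prenyl at the end also keeps its alkene away from the radical oxidation and the ozonolysis used earlier. Precursor **13** has one stereocentre and one alkene fewer. The forward step must alkylate carbon rather than oxygen, C5 rather than C3, and one face of the enolate.

**13 ⇒ 12 ⇒ 8 + 11.** Ring A is opened at C2–C3 (intramolecular Claisen condensation of triketo ester **12**) and then at C5–C6 (acylation of the dianion of diketone **11** by lactone **8**). The two carbonyls on the spiro carbon both come from the malonate and must be told apart, because C6 ends next to C5 and C2 next to C3. A [3+3] union of a symmetrical diacid derivative with a bis-enol ether cannot do this and would give both spiro epimers. In **8** one carbonyl is a lactone and the other a methyl ester, so the order of the two acylations is fixed by reactivity and the spiro configuration is decided before ring A exists. **11** brings C3, C4, C5, the C5 methyl and the complete acyl group. The forward steps need the terminal carbanion of the dianion to attack the lactone only, and the central carbon to close onto the ester.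

**11 ⇒ 10 ⇒ 9.** The diketone is cut between C4 and C5 of its octane chain: the methyl-side enolate of (3R)-3-methylpentan-2-one (**10**) is acylated by a propanoyl donor. The reverse polarity (a butanone enolate plus an activated derivative of **9**) is rejected because butanone deprotonates at both α-positions. **10** comes from (R)-2-methylbutanoic acid (**9**) by addition of a methyl nucleophile.

**8 ⇒ 7 ⇒ 5.** The C7'–CH3 bond is cut (methyl addition to ketone **7**), and the ketone is traced to the exocyclic methylene of **5** by ozonolysis through ozonide **6**. Epoxidation of the methylene followed by hydride opening was considered and rejected. Hydride would not spare the esters, and in the bridged lactone the reagent can approach only from the exo face, which for an epoxidation gives the wrong C7' epimer. For a carbon nucleophile the same exo approach gives the right one: methyl exo, hydroxyl endo on the face of ring C. The price is one carbon removed and put back.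

**5 ⇒ 4.** The lactone C–O bond is cut. In hydroxy diester **4** the C3' hydroxyl can reach only the ester on its own face of ring B. Lactonisation therefore makes the malonate carbon stereogenic with the required configuration, and locks ring B in the conformation that step 4 needs. The step adds no carbon but solves two stereochemical problems.

**4 ⇒ 1 + 2.** Three C–C bonds are cut at once: C5'–C4', C3a'–C7a' and C5'–C6'. Stepwise alkylation of a malonate would need a differentiated ten-carbon bis-electrophile with the ring fusion already set. The radical cascade uses both alkenes of **2** as they are, passes through monocyclic malonate **3**, and lets C3' set the two ring-fusion centres. It must start at the vinyl CH2, close 5-exo then 6-endo, and twice end in the less substituted alkene.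

## Roads not taken

**Alternative 1:** Ring C and the bond from the future spiro carbon to C4' would be made by a De Mayo sequence: photocycloaddition of an acyl-trione enol to a tethered vinyl group, then retro-aldol opening to **A1**. The spiro centre would follow by C-alkylation with the epoxide and the C3' carbinol by methyl addition. Its merits are real: ring A is used as an intact acylphloroglucinol-type unit, the key operation needs no reagent, and C5 can be set early on a cheap intermediate, which is better placed than the last-step solution chosen here. The weak points are the photosubstrate, which carries two acyl groups and a prenyl alkene that can also add, and facial control at C3a' from a remote centre. **A1** then still needs a spiro-forming alkylation of an ambident trione by a flexible epoxide side chain, and a methyl addition to a ketone beside an acidic trione. The chosen plan sets against this that C1, C7', C3a' and C7a' are fixed by ring constraints, and that prenyl enters after all oxidations.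

**Alternative 2:** Ring A would be closed last at C1–C6, the ring B carbon of a diketone dianion attacking an ester on the preformed methyl/prenyl carbon to give **A2**. Its clear advantage is that C5 is made beforehand on a small building block by established asymmetric alkylation and cannot be lost; the chosen plan has only ligand control at the last step to set against that. The spiro centre, however, would arise from a hindered ring methine carbanion attacking a neopentyl ester, with its configuration left to axial-versus-equatorial approach and no relay. **A2** also lacks the acyl group, needs two silyl ethers, and leaves the hydrindane and its side chain to be made separately. The chosen plan forms both bonds at the spiro carbon by radical addition at the outset, sets its configuration by lactonisation and needs no protecting group.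

**Alternative 3:** Ring B would be closed at C7'–C7a' by an intramolecular carbonyl-ene reaction of an acetonyl ketone with a cyclopentene, giving **A3**. This forms the ring, the C7' carbinol and C7a' in one concerted step. That is more direct than the ozonolysis and methyl addition used here, which take two steps and exchange a carbon. Against it, an unactivated methyl ketone needs a strong Lewis acid, which the chelating trione would bind and the tertiary carbinol would not survive. The precursor must already hold C1 and C5 in the right sense on ring A with nothing to control either. **A3** finally needs its ring C alkene saturated in the presence of the prenyl alkene. The chosen plan takes longer over C7' but controls every ring stereocentre explicitly.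

Key step: step 1

## Assumptions

- (S)-Linalool of high enantiomeric purity is taken as the commercial material.
- The acyl triones **12**–**14** are mixtures of enol tautomers; each is written in one form and the CIP descriptors refer to that form.
- Metal enolates, alkoxides and tetrahedral adducts formed and consumed within one operation are treated as the reacting forms of the numbered compounds, not as separate compounds.
- The CIP label of the spiro carbon changes from S (**5**, **7**, **8**) to R (**12**–**14**) only because the priorities of its two carbonyl groups change; its geometry is unchanged.

## Route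

Step 1
Reactants: 1 dimethyl malonate; 2 (S)-linalool, (3S)-3,7-dimethylocta-1,6-dien-3-ol
Product: 4 dimethyl (3S,3aR,7aR)-3-hydroxy-3-methyl-7-methylidene-1,2,3,3a,4,6,7,7a-octahydro-5H-indene-5,5-dicarboxylate, via monocyclic isopropenyl malonate 3 (not isolated)
Conditions: 2 (3 equiv), 1 (1 equiv, slow addition), Mn(OAc)3·2H2O (4.4 equiv), Cu(OAc)2·H2O (0.5 equiv), KOAc (2 equiv), degassed AcOH, 60 °C
Reagents that add atoms: none
Why: Proposed new method: Mn(OAc)3 oxidises the enol of 1 to the electrophilic malonyl radical, which is expected to add to the unsubstituted vinyl terminus of 2 (the future C4'), since the competing carbon of the trisubstituted alkene is shielded by its own substituent. The secondary radical closes ring C 5-exo-trig onto the trisubstituted alkene (C3a'–C7a' bond), helped by the quaternary carbinol in the chain, and Cu(OAc)2 turns the tertiary radical through an organocopper intermediate into the isopropenyl group of 3. A second oxidation at the now monoalkylated malonate carbon gives a radical that closes ring B 6-endo-trig onto the CH2 of this 1,1-disubstituted alkene (C5'–C6' bond), the usual mode for stabilised radicals on 5-substituted hexenyl chains, and divalent copper again ends the sequence at the less substituted, exocyclic alkene. The closest known reaction types are the Mn(OAc)3/Cu(OAc)2 oxidative addition–cyclisation of malonates with alkenes and the oxidative cyclisation of unsaturated malonates; running both in one flask is the new element. C3a' and C7a' are set in the 5-exo closure by C3' of 2: a chair-like transition state with the C3' methyl pseudo-equatorial, together with the cis preference of 1-substituted hexenyl radicals, should place the two new ring C substituents cis to each other and cis to the hydroxyl. The step needs site selectivity for the vinyl group, oxidation of each tertiary radical to the less substituted alkene and 6-endo closure; the excess of 2 keeps malonyl radicals from attacking the alkenes of 3 and 4, and the acetate buffer and fast copper oxidation are meant to keep the tertiary allylic alcohol and the tertiary radicals from ionising.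

Step 2
Reactants: 4 dimethyl (3S,3aR,7aR)-3-hydroxy-3-methyl-7-methylidene-octahydro-5H-indene-5,5-dicarboxylate
Product: 5 methyl (3S,3aR,5S,7aR)-3-methyl-7-methylidene-octahydro-1H-indene-5-carboxylate 5,3-carbolactone (the C5 carboxyl on the face of C3 closed as a δ-lactone onto O3)
Conditions: NaH (1.2 equiv), THF, 0 °C → rt; AcOH quench
Reagents that add atoms: none
Why: Intramolecular transesterification (lactonisation): the C3' alkoxide can reach only the ester on its own face of ring B, so the six-membered lactone closes across the concave face and the weaker base methoxide is released; this makes the former malonate carbon stereogenic (5S), marks its cis carbonyl as the future C6 and locks ring B in the chair that carries the lactone bridge.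

Step 3
Reactants: 5 methylidene lactone ester
Product: 7 methyl (3S,3aR,5S,7aR)-3-methyl-7-oxo-octahydro-1H-indene-5-carboxylate 5,3-carbolactone, via spiro-1,2,4-trioxolane 6 (not isolated)
Conditions: O3, CH2Cl2, −78 °C; then Me2S, −78 °C → rt
Reagents that add atoms: ozone, [O-][O+]=O
Why: Ozonolysis with reductive work-up; the exocyclic methylene is the only alkene present, and C7a' next to the new ketone cannot epimerise because the lactone bridge holds the ring fusion cis.

Step 4
Reactants: 7 keto lactone ester
Product: 8 methyl (3S,3aR,5S,7S,7aR)-7-hydroxy-3,7-dimethyl-octahydro-1H-indene-5-carboxylate 5,3-carbolactone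
Conditions: MeMgBr (1.3 equiv), THF, −78 °C; sat. aq. NH4Cl at −78 °C
Reagents that add atoms: methylmagnesium bromide, C[Mg]Br
Why: Grignard 1,2-addition to the ketone, faster at −78 °C than attack on the lactone or the neopentyl ester; in the bridged lactone (a 2-oxabicyclo[3.3.1]nonane) the endo face of C7' is covered by the lactone oxygen bridge, so methyl enters exo and the hydroxyl ends endo on the face of ring C, which is (7S). Quenching cold keeps the new alkoxide from exchanging lactone partners, which would in any case converge on the same product in step 7.

Step 5
Reactants: 9 (R)-2-methylbutanoic acid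
Product: 10 (3R)-3-methylpentan-2-one
Conditions: MeLi (2.1 equiv), Et2O, 0 °C; inverse quench into cold 1 M HCl
Reagents that add atoms: methyllithium, [Li]C
Why: Addition of methyllithium to the lithium carboxylate gives a dilithium gem-diolate that releases the methyl ketone only on acidic quench, so no tertiary alcohol forms and the α-stereocentre is never exposed to base as a ketone.

Step 6
Reactants: 10 (3R)-3-methylpentan-2-one
Product: 11 (6R)-6-methyloctane-3,5-dione
Conditions: LDA (commercial solution, 1.05 equiv), THF, −78 °C; N-methoxy-N-methylpropanamide (1.3 equiv), −78 → 0 °C; 1 M HCl
Reagents that add atoms: N-methoxy-N-methylpropanamide, CCC(=O)N(C)OC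
Why: Kinetic deprotonation with LDA takes the methyl group, not the stereogenic methine, and the lithium enolate acylates the N-methoxy-N-methylamide (Claisen-type acylation of a ketone enolate); the chelated tetrahedral adduct holds until work-up, so the acidic diketone does not form while enolate is present.

Step 7
Reactants: 8 hydroxy lactone ester; 11 (6R)-6-methyloctane-3,5-dione
Product: 12 methyl (3S,3aR,5R,7S,7aR)-5-[(6R)-2,6-dimethyl-3,5-dioxooctanoyl]-3,7-dihydroxy-3,7-dimethyl-octahydro-1H-indene-5-carboxylate (side-chain C2 enolisable, not assigned)
Conditions: 11 (2.0 equiv), LDA (commercial solution, 5.0 equiv), THF, −78 → 0 °C; then 8, −78 → 0 °C; AcOH quench at −78 °C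
Reagents that add atoms: none
Why: Acylation of a 1,3-diketone dianion at its terminal carbanion: the second deprotonation of 11 takes its C2 methylene rather than the more substituted stereogenic C6 methine, and this carbanion opens the lactone, whose carbonyl is held in the reactive s-trans ester geometry and is more electrophilic than the neighbouring neopentyl methyl ester. The spare equivalent of LDA takes the C7' hydroxyl proton and the second equivalent of dianion the acidic proton of the product; since only the lactone carbonyl reacts, the spiro-carbon geometry is carried over and the new C5–C6 bond sits on the correct carbonyl.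

Step 8
Reactants: 12 triketo ester diol
Product: 13 (1R,3'S,3a'R,7'S,7a'R)-3',4,6,7'-tetrahydroxy-3',5,7'-trimethyl-3-[(2R)-2-methylbutanoyl]-1',2',3',3a',4',6',7',7a'-octahydrospiro[cyclohexa-3,5-diene-1,5'-inden]-2-one (dienol form of the 5-methyl acyl trione)
Conditions: KOt-Bu (4 equiv), THF, 0 °C → rt; 1 M HCl to pH 3
Reagents that add atoms: none
Why: Intramolecular Claisen (Dieckmann-type) condensation of a 5-oxo ester: the central carbon of the triketone dianion attacks the methyl ester and closes ring A as a six-membered ring (C2–C3 bond), the only closure open to a carbon nucleophile because the ester α-carbon has no hydrogen. Deprotonation of the strongly acidic acyl trione drives the closure, the C6 ketone is protected as part of the enolate, and the side-chain methine would be a third deprotonation and should stay untouched.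

Step 9
Reactants: 13 spiro 5-methyl acyl trione
Product: 14 (1R,3'S,3a'R,5S,7'S,7a'R)-3',4,7'-trihydroxy-3',5,7'-trimethyl-5-(3-methylbut-2-en-1-yl)-3-[(2R)-2-methylbutanoyl]-1',2',3',3a',4',6',7',7a'-octahydrospiro[cyclohex-3-ene-1,5'-indene]-2,6-dione (target, CNP0236509.3)
Conditions: Pd2(dba)3·CHCl3 (2.5 mol %), (1R,2R)-N,N'-bis[2-(diphenylphosphanyl)benzoyl]cyclohexane-1,2-diamine (7.5 mol %), prenyl acetate (1.2 equiv), Et3N (1.2 equiv), degassed CH2Cl2, 0 °C → rt
Reagents that add atoms: 3-methylbut-2-en-1-yl acetate, CC(C)=CCOC(C)=O
Why: Tsuji–Trost allylic alkylation: zerovalent palladium ionises prenyl acetate and the soft trione enolate of 13 attacks the unsubstituted allyl terminus from outside the metal at C5, the carbon used in classical C-alkylation of such acyl triones; O-prenyl ethers re-ionise and funnel to the C-alkylated product. C5 is four bonds from the nearest stereocentre, so the substrate offers no bias and the chiral pocket of the ligand decides which enolate face reacts; the sense of induction for this enolate class has to be confirmed in the first run, and the enantiomeric ligand is used if the C5 epimer forms.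

## Compound list

1 | dimethyl malonate | COC(=O)CC(=O)OC | starting material
2 | (S)-linalool, (3S)-3,7-dimethylocta-1,6-dien-3-ol | C=C[C@@](C)(O)CCC=C(C)C | starting material
3 | dimethyl 2-{[(1R,2S,5R)-2-hydroxy-2-methyl-5-(prop-1-en-2-yl)cyclopentyl]methyl}propanedioate (formed and consumed in step 1) | COC(=O)C(C(=O)OC)C[C@@H]1[C@@H](CC[C@]1(C)O)C(C)=C | intermediate
4 | dimethyl (3S,3aR,7aR)-3-hydroxy-3-methyl-7-methylidene-octahydro-5H-indene-5,5-dicarboxylate | COC(=O)C1(C(=O)OC)C[C@@H]2[C@@H](CC[C@]2(C)O)C(=C)C1 | intermediate
5 | methyl (3S,3aR,5S,7aR)-3-methyl-7-methylidene-octahydro-1H-indene-5-carboxylate 5,3-carbolactone | COC(=O)[C@@]12C[C@@H]3[C@@H](CC[C@]3(C)OC1=O)C(=C)C2 | intermediate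
6 | secondary ozonide of 5: C7 is the spiro carbon of a 1,2,4-trioxolane, both configurations at that carbon (formed and consumed in step 3) | COC(=O)[C@@]12C[C@@H]3[C@@H](CC[C@]3(C)OC1=O)C1(OCOO1)C2 | intermediate
7 | methyl (3S,3aR,5S,7aR)-3-methyl-7-oxo-octahydro-1H-indene-5-carboxylate 5,3-carbolactone | COC(=O)[C@@]12C[C@@H]3[C@@H](CC[C@]3(C)OC1=O)C(=O)C2 | intermediate
8 | methyl (3S,3aR,5S,7S,7aR)-7-hydroxy-3,7-dimethyl-octahydro-1H-indene-5-carboxylate 5,3-carbolactone | COC(=O)[C@@]12C[C@@H]3[C@@H](CC[C@]3(C)OC1=O)[C@@](C)(O)C2 | intermediate
9 | (R)-2-methylbutanoic acid | CC[C@@H](C)C(O)=O | starting material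
10 | (3R)-3-methylpentan-2-one | CC[C@@H](C)C(C)=O | intermediate
11 | (6R)-6-methyloctane-3,5-dione | CC[C@@H](C)C(=O)CC(=O)CC | intermediate
12 | methyl (3S,3aR,5R,7S,7aR)-5-[(6R)-2,6-dimethyl-3,5-dioxooctanoyl]-3,7-dihydroxy-3,7-dimethyl-octahydro-1H-indene-5-carboxylate (side-chain C2 not assigned) | COC(=O)[C@@]1(C[C@@H]2[C@@H](CC[C@]2(C)O)[C@@](C)(O)C1)C(=O)C(C)C(=O)CC(=O)[C@H](C)CC | intermediate
13 | (1R,3'S,3a'R,7'S,7a'R)-3',4,6,7'-tetrahydroxy-3',5,7'-trimethyl-3-[(2R)-2-methylbutanoyl]-octahydrospiro[cyclohexa-3,5-diene-1,5'-inden]-2-one | CC[C@@H](C)C(=O)C1=C(O)C(C)=C(O)[C@]2(C[C@@H]3[C@@H](CC[C@]3(C)O)[C@@](C)(O)C2)C1=O | intermediate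
14 | (1R,3'S,3a'R,5S,7'S,7a'R)-3',4,7'-trihydroxy-3',5,7'-trimethyl-5-(3-methylbut-2-en-1-yl)-3-[(2R)-2-methylbutanoyl]-octahydrospiro[cyclohex-3-ene-1,5'-indene]-2,6-dione | CC[C@@H](C)C(=O)C1=C(O)[C@](C)(CC=C(C)C)C(=O)[C@]2(C[C@@H]3[C@@H](CC[C@]3(C)O)[C@@](C)(O)C2)C1=O | target

## Step count and uncertain steps

Total: 9 steps. Longest linear sequence: 7 steps (steps 1–4 and 7–9 from **1** and **2**); steps 5 and 6 form a two-step branch from **9**.

**Step 1 (key step).** Several processes can divert the cascade:
- malonyl radical attack at the trisubstituted alkene instead of the vinyl group;
- ionisation of a tertiary radical, with capture by the cis hydroxyl or loss of a proton towards the more substituted alkene, before the second ring can close;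
- further radical addition to the 1,1-disubstituted alkenes of the intermediate and the product;
- acid-induced ionisation of the tertiary allylic alcohol;
- incomplete facial control in the 5-exo closure.

Fallback by known chemistry, from **2** to **4**: visible-light atom-transfer radical addition of dimethyl 2-bromomalonate (Ru(bpy)3Cl2, LiBr, DMF/H2O, blue light) to the vinyl group, with 5-exo closure and bromine transfer. This should give the tertiary bromide dimethyl 2-{[(1R,2S,5R)-5-(2-bromopropan-2-yl)-2-hydroxy-2-methylcyclopentyl]methyl}propanedioate F1 under neutral conditions. Dehydrobromination with DBU in toluene would give **3**, now isolated and purified. The separately precedented oxidative 6-endo cyclisation of this unsaturated malonate with Mn(OAc)3·2H2O (2.2 equiv) and Cu(OAc)2·H2O in AcOH rejoins the route at **4**.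

**Step 7.** Three things may go wrong: competing attack of the dianion at the methyl ester, slow addition of a hindered secondary carbanion to a neopentyl-type carbonyl, and proton exchange at the stereogenic methine of the dianion with erosion of configuration. Fallback from **8** to **13**, with a nucleophile that has no stereocentre and can be used in large excess:
- the dianion of methyl 3-oxopentanoate (NaH, then n-BuLi) opens the lactone to methyl (3S,3aR,5R,7S,7aR)-3,7-dihydroxy-5-(5-methoxy-2-methyl-3,5-dioxopentanoyl)-3,7-dimethyl-octahydro-1H-indene-5-carboxylate F2;
- KOt-Bu closes ring A to the 3-methoxycarbonyl spiro trione F3;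
- saponification and acidification with loss of CO2 give the 5-methyl spiro trione without acyl group F4;
- the acyl group is then put on C3 with acid **9**, DCC and DMAP (O-acylation followed by DMAP-mediated acyl shift to carbon, as used for cyclic 1,3-diones), which returns to the route at **13**.

**Step 8.** The enolate may close through oxygen to an enol lactone, the neopentyl ester may be too hindered to react, or alkoxide may cleave the triketone by retro-Claisen. Fallback from **12** to **13**: SN2 demethylation of the ester with LiI in pyridine at reflux gives the triketo acid (3S,3aR,5R,7S,7aR)-5-[(6R)-2,6-dimethyl-3,5-dioxooctanoyl]-3,7-dihydroxy-3,7-dimethyl-octahydro-1H-indene-5-carboxylic acid F5. Activation with DCC and DMAP then acylates the diketone intramolecularly, by way of the O-acyl compound and acyl shift to carbon, to give **13**.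

**Step 9.** The ligand may discriminate the two faces at C5 poorly, the nucleophile may attack the substituted terminus of the prenyl–palladium intermediate (reverse prenyl), or some material may be lost to O-alkylation. Fallback from **13** to **14**: the same palladium/ligand system with allyl acetate, whose symmetrical allyl terminus removes the regiochemical question and is the case where ligand control over prochiral 1,3-dicarbonyl nucleophiles is best established. This gives the C5-allyl compound (1R,3'S,3a'R,5S,7'S,7a'R)-3',4,7'-trihydroxy-3',5,7'-trimethyl-3-[(2R)-2-methylbutanoyl]-5-(prop-2-en-1-yl)-octahydrospiro[cyclohex-3-ene-1,5'-indene]-2,6-dione F6. Cross-metathesis with 2-methylbut-2-ene (second-generation Grubbs catalyst) converts allyl into prenyl and gives **14**.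

## Further compounds

F1 | step 1 | dimethyl 2-{[(1R,2S,5R)-5-(2-bromopropan-2-yl)-2-hydroxy-2-methylcyclopentyl]methyl}propanedioate | COC(=O)C(C(=O)OC)C[C@@H]1[C@@H](CC[C@]1(C)O)C(C)(C)Br
F2 | step 7 | methyl (3S,3aR,5R,7S,7aR)-3,7-dihydroxy-5-(5-methoxy-2-methyl-3,5-dioxopentanoyl)-3,7-dimethyl-octahydro-1H-indene-5-carboxylate | COC(=O)[C@@]1(C[C@@H]2[C@@H](CC[C@]2(C)O)[C@@](C)(O)C1)C(=O)C(C)C(=O)CC(=O)OC
F3 | step 7 | methyl (1R,3'S,3a'R,7'S,7a'R)-3',4,6,7'-tetrahydroxy-3',5,7'-trimethyl-2-oxo-octahydrospiro[cyclohexa-3,5-diene-1,5'-indene]-3-carboxylate | COC(=O)C1=C(O)C(C)=C(O)[C@]2(C[C@@H]3[C@@H](CC[C@]3(C)O)[C@@](C)(O)C2)C1=O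
F4 | step 7 | (1R,3'S,3a'R,7'S,7a'R)-3',4,6,7'-tetrahydroxy-3',5,7'-trimethyl-octahydrospiro[cyclohexa-3,5-diene-1,5'-inden]-2-one | C1=C(O)C(C)=C(O)[C@]2(C[C@@H]3[C@@H](CC[C@]3(C)O)[C@@](C)(O)C2)C1=O
F5 | step 8 | (3S,3aR,5R,7S,7aR)-5-[(6R)-2,6-dimethyl-3,5-dioxooctanoyl]-3,7-dihydroxy-3,7-dimethyl-octahydro-1H-indene-5-carboxylic acid | OC(=O)[C@@]1(C[C@@H]2[C@@H](CC[C@]2(C)O)[C@@](C)(O)C1)C(=O)C(C)C(=O)CC(=O)[C@H](C)CC
F6 | step 9 | (1R,3'S,3a'R,5S,7'S,7a'R)-3',4,7'-trihydroxy-3',5,7'-trimethyl-3-[(2R)-2-methylbutanoyl]-5-(prop-2-en-1-yl)-octahydrospiro[cyclohex-3-ene-1,5'-indene]-2,6-dione | CC[C@@H](C)C(=O)C1=C(O)[C@](C)(CC=C)C(=O)[C@]2(C[C@@H]3[C@@H](CC[C@]3(C)O)[C@@](C)(O)C2)C1=O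
A1 | alternative 1 | acyl trione enol with methyl and prenyl on one ring carbon and a [2-(2-methyloxiran-2-yl)-5-oxocyclopentyl]methyl group on the future spiro carbon | CC[C@@H](C)C(=O)C1=C(O)C(C[C@@H]2[C@@H](CCC2=O)[C@]3(C)CO3)=C(O)[C@@](C)(CC=C(C)C)C1=O
A2 | alternative 2 | bis(triethylsilyl) ether of the spiro trione lacking the 2-methylbutanoyl group | C1=C(O)[C@](C)(CC=C(C)C)C(=O)[C@]2(C[C@@H]3[C@@H](CC[C@]3(C)O[Si](CC)(CC)CC)[C@@](C)(O[Si](CC)(CC)CC)C2)C1=O
A3 | alternative 3 | 1',2'-didehydro derivative of the target (ring C alkene) | CC[C@@H](C)C(=O)C1=C(O)[C@](C)(CC=C(C)C)C(=O)[C@]2(C[C@@H]3[C@@H](C=C[C@]3(C)O)[C@@](C)(O)C2)C1=O
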